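## Structural features

The target is a tricycle. Ring A is a pentasubstituted benzene (methoxy groups at C2, C3 and C4, hydrogen at C1) fused through C4a and C9a to a seven-membered carbocycle, ring B (C5 to C9). C5 is the spiro atom shared with ring C, a cross-conjugated 2,6-dimethoxycyclohexa-2,5-dienone. Ring C has a mirror plane through C5 and its carbonyl carbon, so C5 is quaternary but not stereogenic. The only stereocentres are C7 (methyl, R), C8 (methyl, S) and C9 (benzoyloxy, R); they are contiguous, with methyl/methyl trans and methyl/benzoyloxy trans on ring B. The dienone is fragile (conjugate addition, reduction, acid-induced dienone–phenol rearrangement). The C9 benzoate is a secondary benzylic ester on an electron-rich ring, so it can ionise in strong acid, be hydrogenolysed, or be cleaved or shifted by base. The real difficulty is the contiguous triad on a flexible seven-membered ring, where substrate control is unreliable, together with closing ring B at a quaternary carbon. The key step exploits C6–C7–C8–C9, an unbranched chain CH2–CH(CH3)–CH(CH3)–CH(O)Ar between C5 and C9a. Each of C7, C8 and C9 carries one hydrogen and one simple group, so each can enter as the carbenoid carbon of a one-carbon boronic ester homologation, with the C9 oxygen carried as boron.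

## Logic of the disconnections

17 to 16. The bond cut is C5–C6. Ring C is the dienone form of a para-alkylated phenol, so this single cut removes ring B, the quaternary carbon and the dienone together and postpones the fragile dienone to the last step. The forward step must alkylate the para carbon of a phenoxide in a seven-membered closure, in competition with E2 elimination of a β-branched primary halide and with intermolecular O-alkylation.

16 to 15 to 13 + 14. The C6–I bond is traced to C6–OH, then the biaryl bond C4a–C1′ is cut. This separates ring C as the ready-made boronate 14 and leaves ring A as an aryl bromide. The coupling must work on a bromide flanked by a methoxy group and a branched benzylic carbon, and must tolerate a free phenol, a free primary alcohol and the C9 ester.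

13 to 11 (through 12). The C6–O bond is traced to C6–Si, which makes C6 inert through all the earlier organometallic steps. The silicon-to-oxygen exchange is placed before the biaryl coupling, not after it. In 11 there is no phenol for the peroxide to oxidise and no second electron-rich ring that could trap a C9 cation as a fluorene. The acid stage must cleave the Si–phenyl bond without ionising the C9 ester.

11 to 10 to 9 to 8. The C4a–Br bond, the ester C–O bond and the C9–O bond are removed in turn; C9–O is traced to C9–B. Both free ring positions of 10 are equivalent, so bromination has no regiochemical problem. The boron-to-oxygen exchange must go with retention.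

8 to 5 + 2 + 2 + 4 (through 6 and 7). The bonds cut are C8–C9, C7–C8 and C6–C7. This reduces the whole stereotriad to three achiral building blocks and puts each stereocentre under control of a chiral ligand. Two points need care in the forward direction. The two insertions of 2 need opposite ligand enantiomers, because the C7/C8 methyl pair is syn in the open chain (trans in ring B); one enantiomer used twice would give the anti pair. The carbenoid from 4 is benzylic and configurationally labile, so C9 must be set by a ligand that biases the equilibrium of the lithiated species, not by kinetic deprotonation.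

2 to 1 and 4 to 3. The ester C–O bond of 2 and the carbamate C–O bond of 4 are cut, leading back to a commercial acid and a commercial benzylic alcohol.

## Other disconnections considered

Alternative 1: Ring C is cut at C5–C6′ and at the C2′=C3′ double bond. Forward, the enamine of the C5 aldehyde A2 adds to the vinyl ketone A3, and the methoxy-bearing carbon condenses with the formyl group (Robinson spiroannulation) to give the spiro 2-methoxycyclohexenone A1.
- In favour: the regiochemistry of the aldol closure is fixed by ring size, and C5 is made under mild, nearly neutral conditions.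
- Against: the step creates none of C7, C8 or C9, so A2 must already contain ring B with the complete triad, which leaves the hard problem untouched. C5 becomes a temporary stereocentre in A1, giving two diastereomers that only converge later. A1 is one methoxy group and two unsaturations short of ring C, so α′-oxygenation, O-methylation and dehydrogenation must follow, as well as exchange of the silyl ether for the benzoate.
- Comparison: on the quaternary centre alone this alternative is the better one, because an enamine Michael addition has no competing elimination, unlike the SN2 closure of the chosen plan. On stereocontrol and step economy the chosen plan is better, since it makes the triad in one reagent-controlled operation and reaches ring C at the correct oxidation level from 14.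

Alternative 2: C8 is removed from ring B by cutting C8–C9 and C7–C8. Forward, the silyl enol ether of the six-membered spiro ketone A5 is cyclopropanated (ZnEt2, CH2I2, Simmons–Smith), and FeCl3 opens the siloxycyclopropane to give the ring-expanded enone A4.
- In favour: a six-membered ring closes more easily than a seven-membered one, and the one-carbon insertion is regiospecific.
- Against: A4 is achiral and lacks the C8 methyl, so all three stereocentres would then have to be set by substrate control on a flexible ring (conjugate reduction, enolate methylation, carbonyl reduction). Ring C is already present, so its dienone competes in every reduction, offers two more alkenes to the zinc carbenoid, and is exposed to FeCl3, a Lewis acid and oxidant that can trigger dienone–phenol rearrangement.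
- Comparison: on formation of ring B this alternative is the equal or the better of the chosen plan. On stereochemistry and chemoselectivity the chosen plan is better, because its centres are set on an open chain before any dienone exists. The step count after the key step would be higher here.

Alternative 3: Both C–CH3 bonds are cut. Forward, a chiral phosphoramidite–copper catalyst adds methyl from AlMe3 to C7 of the bare spiro enone A7, and the aluminium enolate is methylated at C8 with CH3I to give the trans-7,8-dimethyl ketone A6.
- In favour: chirality is used catalytically, two C–C bonds and two stereocentres come from one operation, and the route is convergent. On reagent economy per stereocentre this is better than three stoichiometric charges of chiral ligand.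
- Against: A7 carries the ring C dienone, a second acceptor for the methyl nucleophile. Aluminium enolates are sluggish towards CH3I and usually need activation that the dienone may not survive. C9 would still have to be set by reduction of the aryl ketone, with hydride delivered cis to the C8 methyl and selectively over the dienone carbonyl, and no reagent handle guarantees either.
- Comparison: the chosen plan needs more stoichiometric reagent but has no chemoselectivity problem, because the dienone appears only in its last step, and it controls C9 by the same logic as C7 and C8.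

Key step: step 3

Remarks on the chemistry:
- Compounds 5 and 14 and both enantiomers of sparteine are taken as purchased.
- The lithiated carbamate from 4 is treated as configurationally labile. The (S,S)-bis(oxazoline) ligand, 2,2′-(pentane-3,3-diyl)bis[(4S)-4-isopropyl-4,5-dihydrooxazole], is assumed to favour the (R)-configured organolithium; the sense of induction is unverified, and if a model boronic ester shows the opposite sense, the (R,R) ligand is used instead.

## Route

Step 1
Reactants: 1 2,4,6-triisopropylbenzoic acid
Product: 2 ethyl 2,4,6-triisopropylbenzoate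
Conditions: EtI, K2CO3, DMF, 40 °C
Reagents that add atoms: iodoethane, CCI
Why: SN2 O-alkylation of the potassium carboxylate; the reacting oxygen lies outside the shield of the two ortho isopropyl groups, so the hindered acid should esterify cleanly where acyl substitution would be slow.

Step 2
Reactants: 3 3,4,5-trimethoxybenzyl alcohol
Product: 4 3,4,5-trimethoxybenzyl N,N-diisopropylcarbamate
Conditions: i-Pr2NC(O)Cl, Et3N, CH2Cl2, reflux
Reagents that add atoms: N,N-diisopropylcarbamoyl chloride, CC(C)N(C(C)C)C(Cl)=O
Why: Carbamoylation (acyl substitution) of the primary benzylic alcohol; the carbamate later directs and stabilises α-lithiation and serves as the leaving group on C9.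

Step 3
Reactants: 5 2-[(dimethylphenylsilyl)methyl]-4,4,5,5-tetramethyl-1,3,2-dioxaborolane; 2 ethyl 2,4,6-triisopropylbenzoate (two separate portions); 4 3,4,5-trimethoxybenzyl N,N-diisopropylcarbamate
Product: 8 2-[(1R,2R,3S)-4-(dimethylphenylsilyl)-2,3-dimethyl-1-(3,4,5-trimethoxyphenyl)butyl]-4,4,5,5-tetramethyl-1,3,2-dioxaborolane, via (R)-silylpropyl boronic ester 6 (not isolated), via (2S,3S)-dimethylbutyl boronic ester 7 (not isolated)
Conditions: (a) 2, s-BuLi, (−)-sparteine, Et2O, −78 °C; 5, then 35 °C; (b) 2, s-BuLi, (+)-sparteine, Et2O, −78 °C; crude 6, then 35 °C; (c) 4, s-BuLi, (S,S)-bis(oxazoline) ligand, Et2O, −78 °C; crude 7, then rt; acid and base washes after each cycle, no chromatography until 8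
Reagents that add atoms: none
Why: Each cycle is a lithiation–borylation: s-BuLi and the chiral ligand generate an α-oxygenated organolithium (a carbenoid) that adds to boron with retention to give a tetracoordinate boronate, and on warming the carbon group on boron shifts to the carbenoid carbon anti to the departing benzoate or carbamate (1,2-metallate rearrangement, inversion at the carbenoid carbon, retention in the migrating carbon). In cycle (a) (−)-sparteine removes the pro-S proton of 2, the configurationally stable (S)-carbenoid captures 5, and migration of the silylmethyl group forms C6–C7 and should give (R)-6. In cycle (b) the (R)-carbenoid from (+)-sparteine is required, because the two methyl groups must be syn in the open chain (trans in ring B); migration of C7 forms C7–C8 and should give (2S,3S)-7. In cycle (c) the lithiated benzylic carbamate is not configurationally stable, so its configuration is fixed by equilibration of the two diastereomeric ligand complexes under the bis(oxazoline) ligand; retentive borylation and migration of C8 form C8–C9 and should give (1R)-8. The closest known reaction type is the iterative, reagent-controlled homologation of boronic esters with lithiated benzoates and carbamates, a stereospecific relative of the Matteson homologation; no ring is closed. All three stereocentres are controlled by the ligand-bound carbenoid and not by the growing chain, whose boron-bearing carbon cannot epimerise. The step needs exactly one insertion per cycle: in cycles (a) and (b) free carbenoid decomposes on warming before the boronate rearranges, and in cycle (c) a small excess of carbenoid and the hindered boron of 8 limit a second insertion. It also needs intermediates free of diamine and of acid 1, which the washes between cycles provide.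

Step 4
Reactants: 8 2-[(1R,2R,3S)-4-(dimethylphenylsilyl)-2,3-dimethyl-1-(3,4,5-trimethoxyphenyl)butyl]-4,4,5,5-tetramethyl-1,3,2-dioxaborolane
Product: 9 (1R,2S,3S)-4-(dimethylphenylsilyl)-2,3-dimethyl-1-(3,4,5-trimethoxyphenyl)butan-1-ol
Conditions: H2O2, NaOH, THF/H2O, 0 °C to rt
Reagents that add atoms: hydrogen peroxide, OO
Why: Boronic ester oxidation; hydroperoxide adds to boron and C9 shifts from boron to oxygen with retention, so the C–B configuration becomes the (1R) C–O configuration, and the phenylsilane is inert because silicon carries no heteroatom.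

Step 5
Reactants: 9 (1R,2S,3S)-4-(dimethylphenylsilyl)-2,3-dimethyl-1-(3,4,5-trimethoxyphenyl)butan-1-ol
Product: 10 (1R,2S,3S)-4-(dimethylphenylsilyl)-2,3-dimethyl-1-(3,4,5-trimethoxyphenyl)butyl benzoate
Conditions: BzCl, Et3N, DMAP (cat.), CH2Cl2, 0 °C to rt
Reagents that add atoms: benzoyl chloride, O=C(Cl)c1ccccc1
Why: DMAP-catalysed acylation of the secondary benzylic alcohol; no bond to a stereocentre is broken.

Step 6
Reactants: 10 (1R,2S,3S)-4-(dimethylphenylsilyl)-2,3-dimethyl-1-(3,4,5-trimethoxyphenyl)butyl benzoate
Product: 11 (1R,2S,3S)-1-(2-bromo-3,4,5-trimethoxyphenyl)-4-(dimethylphenylsilyl)-2,3-dimethylbutyl benzoate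
Conditions: NBS (1.0 equiv), MeCN, 0 °C to rt, dark
Reagents that add atoms: N-bromosuccinimide, O=C1CCC(=O)N1Br
Why: Electrophilic aromatic bromination; the two free ring positions are equivalent and activated by ortho and para methoxy groups, so one equivalent should give a single monobromide at the future C4a, while the phenyl ring on silicon is far less nucleophilic under these conditions.

Step 7
Reactants: 11 (1R,2S,3S)-1-(2-bromo-3,4,5-trimethoxyphenyl)-4-(dimethylphenylsilyl)-2,3-dimethylbutyl benzoate
Product: 13 (1R,2S,3S)-1-(2-bromo-3,4,5-trimethoxyphenyl)-4-hydroxy-2,3-dimethylbutyl benzoate, via fluorosilane 12 (not isolated)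
Conditions: HBF4·OEt2, CH2Cl2, 0 °C to rt; then H2O2, KF, KHCO3, THF/MeOH, rt
Reagents that add atoms: hydrogen peroxide, OO
Why: Fleming–Tamao oxidation in two stages: ipso-protonation of the phenyl ring on silicon expels benzene and leaves fluorosilane 12, whose C6–Si bond then rearranges to C6–O under fluoride and peroxide; it is run before the biaryl and the phenol exist, so no neighbouring electron-rich ring can trap a C9 cation and nothing peroxide-sensitive is present.

Step 8
Reactants: 13 (1R,2S,3S)-1-(2-bromo-3,4,5-trimethoxyphenyl)-4-hydroxy-2,3-dimethylbutyl benzoate; 14 2,6-dimethoxy-4-(4,4,5,5-tetramethyl-1,3,2-dioxaborolan-2-yl)phenol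
Product: 15 (1R,2S,3S)-4-hydroxy-1-(4′-hydroxy-3′,4,5,5′,6-pentamethoxy-[1,1′-biphenyl]-2-yl)-2,3-dimethylbutyl benzoate
Conditions: Pd(OAc)2, SPhos, K3PO4, dioxane/H2O, 60 °C
Reagents that add atoms: none
Why: Suzuki–Miyaura coupling; zerovalent palladium formed from Pd(OAc)2 and the bulky biaryl phosphine should insert into the hindered, electron-rich C–Br bond, and boronate 14, which has no ortho substituents, transmetallates readily; the phenol and the primary alcohol are tolerated.

Step 9
Reactants: 15 (1R,2S,3S)-4-hydroxy-1-(4′-hydroxy-3′,4,5,5′,6-pentamethoxy-[1,1′-biphenyl]-2-yl)-2,3-dimethylbutyl benzoate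
Product: 16 (1R,2S,3S)-1-(4′-hydroxy-3′,4,5,5′,6-pentamethoxy-[1,1′-biphenyl]-2-yl)-4-iodo-2,3-dimethylbutyl benzoate
Conditions: I2, PPh3, imidazole, CH2Cl2, 0 °C to rt
Reagents that add atoms: iodine, II
Why: Appel iodination; the primary alkoxyphosphonium ion is displaced by iodide (SN2), the phenol cannot be substituted this way, and every ring position ortho or para to the phenol oxygen is already occupied.

Step 10
Reactants: 16 (1R,2S,3S)-1-(4′-hydroxy-3′,4,5,5′,6-pentamethoxy-[1,1′-biphenyl]-2-yl)-4-iodo-2,3-dimethylbutyl benzoate
Product: 17 (7R,8S,9R)-2,3,3′,4,5′-pentamethoxy-7,8-dimethyl-4′-oxo-6,7,8,9-tetrahydrospiro[benzo[7]annulene-5,1′-cyclohexane]-2′,5′-dien-9-yl benzoate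
Conditions: Cs2CO3, DMF (0.005 M), rt to 50 °C
Reagents that add atoms: none
Why: Intramolecular para-C-alkylation of the caesium phenoxide (dearomatising 7-exo-tet SN2) forms C5–C6, ring B and the ring C dienone at once; the phenoxide oxygen cannot reach the iodide, both ortho carbons carry methoxy groups, dilution suppresses intermolecular O-alkylation, and C5 is not stereogenic because ring C is symmetric.

## Compound list

1 | 2,4,6-triisopropylbenzoic acid | CC(C)c1cc(C(C)C)c(C(=O)O)c(C(C)C)c1 | starting material
2 | ethyl 2,4,6-triisopropylbenzoate | CCOC(=O)c1c(C(C)C)cc(C(C)C)cc1C(C)C | intermediate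
3 | 3,4,5-trimethoxybenzyl alcohol | COc1cc(CO)cc(OC)c1OC | starting material
4 | 3,4,5-trimethoxybenzyl N,N-diisopropylcarbamate | COc1cc(COC(=O)N(C(C)C)C(C)C)cc(OC)c1OC | intermediate
5 | 2-[(dimethylphenylsilyl)methyl]-4,4,5,5-tetramethyl-1,3,2-dioxaborolane | C[Si](C)(CB1OC(C)(C)C(C)(C)O1)c1ccccc1 | starting material
6 | 2-[(2R)-1-(dimethylphenylsilyl)propan-2-yl]-4,4,5,5-tetramethyl-1,3,2-dioxaborolane | C[Si](C)(c1ccccc1)C[C@@H](C)B1OC(C)(C)C(C)(C)O1 | intermediate
7 | 2-[(2S,3S)-4-(dimethylphenylsilyl)-3-methylbutan-2-yl]-4,4,5,5-tetramethyl-1,3,2-dioxaborolane | C[Si](C)(c1ccccc1)C[C@@H](C)[C@H](C)B1OC(C)(C)C(C)(C)O1 | intermediate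
8 | 2-[(1R,2R,3S)-4-(dimethylphenylsilyl)-2,3-dimethyl-1-(3,4,5-trimethoxyphenyl)butyl]-4,4,5,5-tetramethyl-1,3,2-dioxaborolane | C[Si](C)(c1ccccc1)C[C@@H](C)[C@H](C)[C@@H](B1OC(C)(C)C(C)(C)O1)c1cc(OC)c(OC)c(OC)c1 | intermediate
9 | (1R,2S,3S)-4-(dimethylphenylsilyl)-2,3-dimethyl-1-(3,4,5-trimethoxyphenyl)butan-1-ol | C[Si](C)(c1ccccc1)C[C@@H](C)[C@H](C)[C@@H](O)c1cc(OC)c(OC)c(OC)c1 | intermediate
10 | (1R,2S,3S)-4-(dimethylphenylsilyl)-2,3-dimethyl-1-(3,4,5-trimethoxyphenyl)butyl benzoate | C[Si](C)(c1ccccc1)C[C@@H](C)[C@H](C)[C@@H](OC(=O)c1ccccc1)c1cc(OC)c(OC)c(OC)c1 | intermediate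
11 | (1R,2S,3S)-1-(2-bromo-3,4,5-trimethoxyphenyl)-4-(dimethylphenylsilyl)-2,3-dimethylbutyl benzoate | C[Si](C)(c1ccccc1)C[C@@H](C)[C@H](C)[C@@H](OC(=O)c1ccccc1)c1cc(OC)c(OC)c(OC)c1Br | intermediate
12 | (1R,2S,3S)-1-(2-bromo-3,4,5-trimethoxyphenyl)-4-(fluorodimethylsilyl)-2,3-dimethylbutyl benzoate | C[Si](C)(F)C[C@@H](C)[C@H](C)[C@@H](OC(=O)c1ccccc1)c1cc(OC)c(OC)c(OC)c1Br | intermediate
13 | (1R,2S,3S)-1-(2-bromo-3,4,5-trimethoxyphenyl)-4-hydroxy-2,3-dimethylbutyl benzoate | OC[C@@H](C)[C@H](C)[C@@H](OC(=O)c1ccccc1)c1cc(OC)c(OC)c(OC)c1Br | intermediate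
14 | 2,6-dimethoxy-4-(4,4,5,5-tetramethyl-1,3,2-dioxaborolan-2-yl)phenol | COc1cc(B2OC(C)(C)C(C)(C)O2)cc(OC)c1O | starting material
15 | (1R,2S,3S)-4-hydroxy-1-(4′-hydroxy-3′,4,5,5′,6-pentamethoxy-[1,1′-biphenyl]-2-yl)-2,3-dimethylbutyl benzoate | OC[C@@H](C)[C@H](C)[C@@H](OC(=O)c1ccccc1)c1cc(OC)c(OC)c(OC)c1-c1cc(OC)c(O)c(OC)c1 | intermediate
16 | (1R,2S,3S)-1-(4′-hydroxy-3′,4,5,5′,6-pentamethoxy-[1,1′-biphenyl]-2-yl)-4-iodo-2,3-dimethylbutyl benzoate | IC[C@@H](C)[C@H](C)[C@@H](OC(=O)c1ccccc1)c1cc(OC)c(OC)c(OC)c1-c1cc(OC)c(O)c(OC)c1 | intermediate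
17 | (7R,8S,9R)-2,3,3′,4,5′-pentamethoxy-7,8-dimethyl-4′-oxo-6,7,8,9-tetrahydrospiro[benzo[7]annulene-5,1′-cyclohexane]-2′,5′-dien-9-yl benzoate | COC1=CC2(C=C(OC)C1=O)C[C@@H](C)[C@H](C)[C@@H](OC(=O)c1ccccc1)c1cc(OC)c(OC)c(OC)c12 | target

## Step count and least certain steps

Total step count: 10. Longest linear sequence: 9 steps (step 1, then steps 3 to 10).

Step 3 (key step). The most likely failure is erosion of configuration at C9. The lithiated benzylic carbamate epimerises, so C9 depends on a thermodynamic preference between two ligand complexes that may be small for the trimethoxyphenyl group or mismatched with the chiral boronic ester 7. Incomplete boronate formation at the hindered boron of 7 and carry-over of diamine or acid 1 between the telescoped cycles are secondary risks; adding MgBr2·OEt2 in MeOH before warming is a possible aid to the last migration.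

Fallback for step 3: C9 is set by ketone reduction instead of by the carbenoid. Boronic ester 7 is purified and homologated with the carbenoid from 4 using s-BuLi and TMEDA without a chiral ligand. This gives 2-[(2R,3S)-4-(dimethylphenylsilyl)-2,3-dimethyl-1-(3,4,5-trimethoxyphenyl)butyl]-4,4,5,5-tetramethyl-1,3,2-dioxaborolane F1 as a mixture at C1. Oxidation with H2O2/NaOH gives the epimeric alcohols (2S,3S)-4-(dimethylphenylsilyl)-2,3-dimethyl-1-(3,4,5-trimethoxyphenyl)butan-1-ol F2. Dess–Martin periodinane converts both into the single aryl ketone (2S,3S)-4-(dimethylphenylsilyl)-2,3-dimethyl-1-(3,4,5-trimethoxyphenyl)butan-1-one F3. Corey–Bakshi–Shibata reduction with BH3·SMe2 and the methyl oxazaborolidine (its enantiomer chosen for the required ketone face), the aryl group acting as the large substituent, should return the (1R) alcohol 9. The ketone must be handled without base to keep C8 intact.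

Step 7. The most likely failure is ionisation of the C9 benzylic ester during the acid stage, leading to elimination or loss of configuration. Perhydrolysis of the benzoate or its shift to the new primary hydroxyl during the basic peroxide stage is a second risk.

Fallback for step 7: silicon is exchanged under basic conditions before any ester is present. Alcohol 9 is treated with t-BuOK in DMSO and then with TBAF, H2O2 and KHCO3; the C9 alkoxide assists cleavage of the Si–phenyl bond. This gives (1R,2S,3S)-2,3-dimethyl-1-(3,4,5-trimethoxyphenyl)butane-1,4-diol F4. TBSCl and imidazole silylate the primary hydroxyl to give (1R,2S,3S)-4-[(tert-butyldimethylsilyl)oxy]-2,3-dimethyl-1-(3,4,5-trimethoxyphenyl)butan-1-ol F5. Benzoylation gives (1R,2S,3S)-4-[(tert-butyldimethylsilyl)oxy]-2,3-dimethyl-1-(3,4,5-trimethoxyphenyl)butyl benzoate F6. NBS gives (1R,2S,3S)-1-(2-bromo-3,4,5-trimethoxyphenyl)-4-[(tert-butyldimethylsilyl)oxy]-2,3-dimethylbutyl benzoate F7. HF·pyridine removes the silyl ether and returns 13.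

Step 8. The most likely failure is slow oxidative addition at the hindered, electron-rich bromide, which lets protodeboronation of 14 take over. Transfer of the benzoyl group from the C9 oxygen to the free primary hydroxyl under warm aqueous base is the second risk. An excess of 14 addresses the first.

Fallback for step 8: the primary hydroxyl is masked during the coupling. Alcohol 13 is converted with Et3SiCl and imidazole into (1R,2S,3S)-1-(2-bromo-3,4,5-trimethoxyphenyl)-2,3-dimethyl-4-[(triethylsilyl)oxy]butyl benzoate F8. Coupling with 14 under the conditions of step 8 gives (1R,2S,3S)-1-(4′-hydroxy-3′,4,5,5′,6-pentamethoxy-[1,1′-biphenyl]-2-yl)-2,3-dimethyl-4-[(triethylsilyl)oxy]butyl benzoate F9. AcOH in THF/H2O removes the silyl ether and returns 15.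

Step 10. The most likely failure is E2 elimination of the β-branched primary iodide to a 1,1-disubstituted alkene, or intermolecular O-alkylation, because closure of a seven-membered ring at a carbon nucleophile is slow.

Fallback for step 10: a far better leaving group is used and the phenoxide is released by fluoride at low temperature instead of by carbonate. Diol 15 is silylated on both hydroxyls (TBSCl, imidazole, DMF) to give (1R,2S,3S)-4-[(tert-butyldimethylsilyl)oxy]-1-{4′-[(tert-butyldimethylsilyl)oxy]-3′,4,5,5′,6-pentamethoxy-[1,1′-biphenyl]-2-yl}-2,3-dimethylbutyl benzoate F10. PPTS in MeOH removes only the alkyl silyl ether, giving (1R,2S,3S)-1-{4′-[(tert-butyldimethylsilyl)oxy]-3′,4,5,5′,6-pentamethoxy-[1,1′-biphenyl]-2-yl}-4-hydroxy-2,3-dimethylbutyl benzoate F11. Tf2O and 2,6-lutidine at −78 °C give the primary triflate (1R,2S,3S)-1-{4′-[(tert-butyldimethylsilyl)oxy]-3′,4,5,5′,6-pentamethoxy-[1,1′-biphenyl]-2-yl}-2,3-dimethyl-4-{[(trifluoromethyl)sulfonyl]oxy}butyl benzoate F12. One equivalent of CsF in MeCN at low temperature unmasks the phenoxide, which should close onto the triflate to give 17.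

## Further compounds

F1 | step 3 | 2-[(2R,3S)-4-(dimethylphenylsilyl)-2,3-dimethyl-1-(3,4,5-trimethoxyphenyl)butyl]-4,4,5,5-tetramethyl-1,3,2-dioxaborolane, both C1 epimers | C[Si](C)(c1ccccc1)C[C@@H](C)[C@H](C)C(B1OC(C)(C)C(C)(C)O1)c1cc(OC)c(OC)c(OC)c1
F2 | step 3 | (2S,3S)-4-(dimethylphenylsilyl)-2,3-dimethyl-1-(3,4,5-trimethoxyphenyl)butan-1-ol, both C1 epimers | C[Si](C)(c1ccccc1)C[C@@H](C)[C@H](C)C(O)c1cc(OC)c(OC)c(OC)c1
F3 | step 3 | (2S,3S)-4-(dimethylphenylsilyl)-2,3-dimethyl-1-(3,4,5-trimethoxyphenyl)butan-1-one | C[Si](C)(c1ccccc1)C[C@@H](C)[C@H](C)C(=O)c1cc(OC)c(OC)c(OC)c1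
F4 | step 7 | (1R,2S,3S)-2,3-dimethyl-1-(3,4,5-trimethoxyphenyl)butane-1,4-diol | OC[C@@H](C)[C@H](C)[C@@H](O)c1cc(OC)c(OC)c(OC)c1
F5 | step 7 | (1R,2S,3S)-4-[(tert-butyldimethylsilyl)oxy]-2,3-dimethyl-1-(3,4,5-trimethoxyphenyl)butan-1-ol | CC(C)(C)[Si](C)(C)OC[C@@H](C)[C@H](C)[C@@H](O)c1cc(OC)c(OC)c(OC)c1
F6 | step 7 | (1R,2S,3S)-4-[(tert-butyldimethylsilyl)oxy]-2,3-dimethyl-1-(3,4,5-trimethoxyphenyl)butyl benzoate | CC(C)(C)[Si](C)(C)OC[C@@H](C)[C@H](C)[C@@H](OC(=O)c1ccccc1)c1cc(OC)c(OC)c(OC)c1
F7 | step 7 | (1R,2S,3S)-1-(2-bromo-3,4,5-trimethoxyphenyl)-4-[(tert-butyldimethylsilyl)oxy]-2,3-dimethylbutyl benzoate | CC(C)(C)[Si](C)(C)OC[C@@H](C)[C@H](C)[C@@H](OC(=O)c1ccccc1)c1cc(OC)c(OC)c(OC)c1Br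
F8 | step 8 | (1R,2S,3S)-1-(2-bromo-3,4,5-trimethoxyphenyl)-2,3-dimethyl-4-[(triethylsilyl)oxy]butyl benzoate | CC[Si](CC)(CC)OC[C@@H](C)[C@H](C)[C@@H](OC(=O)c1ccccc1)c1cc(OC)c(OC)c(OC)c1Br
F9 | step 8 | (1R,2S,3S)-1-(4′-hydroxy-3′,4,5,5′,6-pentamethoxy-[1,1′-biphenyl]-2-yl)-2,3-dimethyl-4-[(triethylsilyl)oxy]butyl benzoate | CC[Si](CC)(CC)OC[C@@H](C)[C@H](C)[C@@H](OC(=O)c1ccccc1)c1cc(OC)c(OC)c(OC)c1-c1cc(OC)c(O)c(OC)c1
F10 | step 10 | (1R,2S,3S)-4-[(tert-butyldimethylsilyl)oxy]-1-{4′-[(tert-butyldimethylsilyl)oxy]-3′,4,5,5′,6-pentamethoxy-[1,1′-biphenyl]-2-yl}-2,3-dimethylbutyl benzoate | CC(C)(C)[Si](C)(C)OC[C@@H](C)[C@H](C)[C@@H](OC(=O)c1ccccc1)c1cc(OC)c(OC)c(OC)c1-c1cc(OC)c(O[Si](C)(C)C(C)(C)C)c(OC)c1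
F11 | step 10 | (1R,2S,3S)-1-{4′-[(tert-butyldimethylsilyl)oxy]-3′,4,5,5′,6-pentamethoxy-[1,1′-biphenyl]-2-yl}-4-hydroxy-2,3-dimethylbutyl benzoate | OC[C@@H](C)[C@H](C)[C@@H](OC(=O)c1ccccc1)c1cc(OC)c(OC)c(OC)c1-c1cc(OC)c(O[Si](C)(C)C(C)(C)C)c(OC)c1
F12 | step 10 | (1R,2S,3S)-1-{4′-[(tert-butyldimethylsilyl)oxy]-3′,4,5,5′,6-pentamethoxy-[1,1′-biphenyl]-2-yl}-2,3-dimethyl-4-{[(trifluoromethyl)sulfonyl]oxy}butyl benzoate | FC(F)(F)S(=O)(=O)OC[C@@H](C)[C@H](C)[C@@H](OC(=O)c1ccccc1)c1cc(OC)c(OC)c(OC)c1-c1cc(OC)c(O[Si](C)(C)C(C)(C)C)c(OC)c1
A1 | alternative 1 | spiro 2-methoxycyclohex-2-enone with silyl ether at C9 (one spiro epimer drawn) | COC1=C[C@]2(CCC1=O)C[C@@H](C)[C@H](C)[C@@H](O[Si](C)(C)C(C)(C)C)c1cc(OC)c(OC)c(OC)c12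
A2 | alternative 1 | ring B C5 carbaldehyde with silyl ether at C9 | O=CC1C[C@@H](C)[C@H](C)[C@@H](O[Si](C)(C)C(C)(C)C)c2cc(OC)c(OC)c(OC)c12
A3 | alternative 1 | 1-methoxybut-3-en-2-one | COCC(=O)C=C
A4 | alternative 2 | ring B enone with C9 ketone, C7–C8 alkene and C7 methyl | COC1=CC2(C=C(OC)C1=O)C/C(C)=C\C(=O)c1cc(OC)c(OC)c(OC)c12
A5 | alternative 2 | six-membered spiro ketone with α-methyl group | COC1=CC2(C=C(OC)C1=O)CC(C)C(=O)c1cc(OC)c(OC)c(OC)c12
A6 | alternative 3 | trans-7,8-dimethyl spiro ketone | COC1=CC2(C=C(OC)C1=O)C[C@@H](C)[C@H](C)C(=O)c1cc(OC)c(OC)c(OC)c12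
A7 | alternative 3 | bare spiro enone with C9 ketone and C7–C8 alkene | COC1=CC2(C=C(OC)C1=O)C/C=C\C(=O)c1cc(OC)c(OC)c(OC)c12
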